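## Structural features

The target is a flavone: a 4H-chromen-4-one (rings A and C) with hydroxyl groups at C5 and C7, joined through C2 to C1' of a benzene ring B. Ring B is 1,3,4,5-tetrasubstituted: the C4' hydroxyl is para to C1' and is flanked by a prenyl group at C3' and a (2R)-2-hydroxy-3-methylbut-3-enyl group at C5'. The only stereocentre is the secondary allylic carbinol C2'' of the C5' arm (O > isopropenyl > benzylic CH2 > H, hence R); it has no stereogenic neighbour. The fragile groups are the isopropenyl carbinol (ionisation or dehydration under acid), the prenyl olefin ortho to a free phenol (acid-induced closure to a chroman), the electron-rich phenols, and the pyranone, which opens at C2 with hard nucleophiles or strong base. The real difficulty is ring B, not the flavone nucleus: two five-carbon arms that differ only in oxidation pattern and in one stereocentre must sit on the two ortho positions of the same phenol, and neither phenol C-alkylation nor late oxidation of a diprenyl phenol can tell these positions apart. The key step exploits the fact that C2'–C3'(alkyl)–C4'(O)–C5'(alkyl) of ring B is the carbon chain of a 2,4-dialkyl-1-methoxy-3-silyloxybuta-1,3-diene, while C1'–C6' is a terminal alkyne bearing the chromone; since C3' and C5' are interchangeable on ring B, either diene end may carry either arm.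

## Logic of the disconnections

26 ⇒ 25. The O–Si bonds at C7–O and C2''–O are cut. Both hydroxyls stay masked to the end so that a single fluoride treatment finishes the synthesis; C5–OH (chelated) and C4'–OH (revealed by the key step) need no protection. The forward step must spare the pyranone and the allylic alcohol, hence buffered fluoride.

25 ⇒ 14 + 22. The ring bonds C1'–C2' and C5'–C6' are cut, with formal re-addition of methanol across C2'/C5' and of a silyl group on C4'–O. Ring B becomes the point of convergence: 14 carries both arms and the stereocentre, 22 carries rings A and C. A tetrasubstituted arene is thereby reduced to an acyclic diene and a monosubstituted alkyne. The forward step needs a sufficiently electron-poor alkyne, matched polarisation for the para relationship, and neutral conditions that keep the silyl enol ether and the allylic silyl ether intact.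

14 ⇒ 13 ⇒ 11. The enol O–Si bond is cut first, then the O–CH3 bond and the C–C bond to the one-carbon unit at C1. The diene is the double enol derivative of a 2-formyl ketone, so it comes from a simple dialkyl ketone and a formyl source. The forward steps need enolisation at the α'-methylene and an outward (Z) enol geometry; the site of formylation is irrelevant because both regioisomers give the same arene.

11 ⇒ 10 ⇒ 7 + 8 (through 9). The bond between the carbonyl carbon and the homoprenyl chain is cut. This separates the achiral prenyl arm, a commercial C6 bromide, from the chiral arm. The forward sequence is organomagnesium addition and re-oxidation; the transient carbinol centre of 10 is erased.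

7 ⇒ 6 ⇒ 4. The aldehyde is traced to a terminal vinyl group by anti-Markovnikov hydration and oxidation. The forward step must distinguish the monosubstituted vinyl group from the 1,1-disubstituted isopropenyl group.

4 ⇒ 3 ⇒ 1. The O–Si bond and then the bond between the carbinol carbon and the allyl CH2 are cut. The only stereocentre is thus set by reagent control on a small achiral enal at the very start. The forward step needs high Re-face selectivity and clean 1,2-addition.

22 ⇒ 21 ⇒ 20 ⇒ 19 ⇒ 18. The terminal alkyne carbon is removed (one-carbon homologation of an aldehyde), the aldehyde is traced through the primary alcohol to the ester, and the C7 O–Si bond is cut. The forward sequence needs a chemoselective ester reduction beside the pyranone and a homologation mild enough for an aryl silyl ether.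

18 ⇒ 15 + 16. C2–C3 (Claisen condensation) and O1–C2 (cyclodehydration) are cut. Two bulk chemicals result, and the symmetry of 15 removes any regiochemical question.

## Other disconnections considered

Alternative 1: Ring B is cut at C4'–C5', C2'–C3' and C1'–C6' into three alkynes: an ynol ether (C3'≡C4', prenyl on C3'), the propargylic alkyne of the chiral arm (C5'≡C6') and 22 (C1'≡C2').
- Forward step: the silicon-tethered diyne A1, in which a diisopropylsilylene links the ynol oxygen to the carbinol oxygen, would be cyclotrimerised with 22 by RhCl(PPh3)3. This would give the silylene-bridged flavone A2, closing ring B together with a seven-membered dioxasilepine; fluoride would then free three hydroxyls at once.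
- In its favour: the ring-forming step loses no atoms, which is better than the chosen step (methanol and a silyl group are expelled). One silicon protects two oxygens. The late convergence with 22 and the single deprotection are equal. A1 should need fewer steps than 14 (no hydroboration, organomagnesium addition, two oxidations or formylation), which is better on step count if A1 can be made.
- Against it: the tether fixes only C4'–C5'. The orientation in which 22 inserts into the rhodacyclopentadiene rests on a steric preference (chromonyl carbon away from the prenyl-bearing C3'), not on an electronic rule. A1 is a silyl ynol ether of a dialkoxysilane: hydrolytically labile and prone to C-silylation when made from an ynolate. The electron-rich ynol ether and the electron-poor 22 may each oligomerise on monovalent rhodium, and the two isolated olefins can enter enyne pathways.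
- Comparison: the chosen cycloaddition has one regiochemical event governed by matched polarisation, and its diene comes from robust carbonyl chemistry. It was preferred although it is longer.

Alternative 2: No skeletal bond is cut; the C2''–O bond and the isopropenyl unsaturation are traced back to a second prenyl group.
- Forward step: the symmetric bis-silylated diprenyl flavone A3 would be mono-epoxidised by the chiral dioxirane from the fructose-derived ketone, KHSO5 and K2CO3 (Shi epoxidation) to the (R)-epoxide A4. Base-induced opening towards a methyl group would give the allylic alcohol A5, and fluoride the target.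
- In its favour: A3 has a symmetric ring B and should be reachable in few steps by double ortho-prenylation of a para-hydroxyaryl carbonyl compound and standard flavone formation with 15, so the step count would be clearly lower (better). Trisubstituted olefins are the best substrates for this epoxidation, so enantiocontrol should equal that of the allylboration. The plan follows the presumed biogenesis.
- Against it: the two prenyl groups are equivalent, so mono-epoxidation is statistical and must be stopped at partial conversion and separated from starting material and bis-epoxide. The aqueous carbonate medium threatens the aryl silyl ethers and the pyranone, and once the C4' oxygen is freed it should open the epoxide to a dihydrobenzofuran or chroman. Isomerising A4 to the less substituted allylic alcohol needs a strongly basic aluminium amide that is hard to reconcile with the chelated phenol and pyranone; selenide-based openings would attack the secondary carbon and give the wrong allylic alcohol.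
- Comparison: the chosen plan spends more steps but places each arm by a separate C–C bond formation and sets the stereocentre on a small achiral aldehyde with no statistical element.

Alternative 3: Ring A is cut at C8–C8a, C5–C6, C7–C8 and C4a–C5.
- Forward step: the diazoacetyl pyranone A6, with ring B complete, would undergo photochemical Wolff rearrangement to a pyranonylketene. (2+2) addition of triisopropylsiloxyacetylene A7, four-electron opening of the cyclobutenone and six-electron electrocyclisation of the dienylketene (Danheiser benzannulation) would give flavone A8.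
- In its favour: the regiochemistry is inherent (ketene carbon becomes C5–OH, siloxy carbon becomes C7), which equals the chosen plan in built-in regiocontrol. It is better in one respect: the C5 and C7 oxygens emerge already differentiated without a selective silylation. The conditions are neutral.
- Against it: the strategic step builds ring A, which is available complete in 15. Ring B with its two arms and stereocentre must still be made beforehand and then carried through pyranone construction and diazo transfer, so the alternative adds to the hard part. The ketene could be intercepted by the prenyl and isopropenyl olefins, the pyranone chromophore competes for light, and the electrocyclisation must engage the pyranone double bond.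
- Comparison: step economy is judged worse, and the chosen plan places its ring-forming step where the structural difficulty lies.

Key step: step 14

Assumption: in step 7 the formyl group may enter at either α-methylene of 11; both regioisomers converge on the same ring B after steps 8 and 14, so the route is written for the isomer with the prenyl group on the formylated carbon.
Assumption: (+)-B-allyldiisopinocampheylborane denotes the reagent of the (−)-α-pinene series, used as its commercial solution.

Step 1
Reactants: 1 methacrolein (2-methylprop-2-enal)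
Product: 3 (R)-2-methylhexa-1,5-dien-3-ol, via borinate ester 2 (not isolated)
Conditions: (+)-Ipc2B(allyl), Et2O, −78 °C; then NaOH, H2O2, 0 °C → rt
Reagents that add atoms: (+)-B-allyldiisopinocampheylborane, C=CCB([C@H]1C[C@H]2C[C@@H]([C@@H]1C)C2(C)C)[C@H]1C[C@H]2C[C@@H]([C@@H]1C)C2(C)C
Why: Brown allylboration through a closed chair (Zimmerman–Traxler) transition state; the isopinocampheyl groups of the (−)-α-pinene series deliver the allyl group to the Re face of the formyl group, which makes the carbinol centre (R). Boron binds only the carbonyl oxygen, so addition is 1,2, and oxidative work-up cleaves borinate 2.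

Step 2
Reactants: 3 (R)-2-methylhexa-1,5-dien-3-ol
Product: 4 (R)-tert-butyldimethyl[(2-methylhexa-1,5-dien-3-yl)oxy]silane
Conditions: TBSCl, imidazole, DMF, rt
Reagents that add atoms: tert-butyldimethylsilyl chloride, CC(C)(C)[Si](C)(C)Cl
Why: Standard silylation of a secondary alcohol; the silyl ether should survive the borane, organomagnesium, enolate and thermal steps and fall to fluoride at the end.

Step 3
Reactants: 4 (R)-tert-butyldimethyl[(2-methylhexa-1,5-dien-3-yl)oxy]silane
Product: 6 (R)-4-(tert-butyldimethylsilyloxy)-5-methylhex-5-en-1-ol, via trialkylborane 5 (not isolated)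
Conditions: Sia2BH (from BH3·THF and 2-methylbut-2-ene), THF, 0 °C; then NaOH, H2O2, 0 °C → rt
Reagents that add atoms: hydrogen peroxide, OO
Why: Anti-Markovnikov hydroboration–oxidation; the hindered dialkylborane should add to the monosubstituted vinyl group much faster than to the 1,1-disubstituted isopropenyl group, which is further shielded by the adjacent silyloxy-bearing carbon. The stereocentre is not involved.

Step 4
Reactants: 6 (R)-4-(tert-butyldimethylsilyloxy)-5-methylhex-5-en-1-ol
Product: 7 (R)-4-(tert-butyldimethylsilyloxy)-5-methylhex-5-enal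
Conditions: Dess–Martin periodinane, CH2Cl2, 0 °C → rt
Reagents that add atoms: none
Why: Dess–Martin oxidation of a primary alcohol to the aldehyde under near-neutral conditions, without over-oxidation and without effect on the silyl ether or the olefin.

Step 5
Reactants: 7 (R)-4-(tert-butyldimethylsilyloxy)-5-methylhex-5-enal; 8 5-bromo-2-methylpent-2-ene
Product: 10 (3R,6RS)-3-(tert-butyldimethylsilyloxy)-2,10-dimethylundeca-1,9-dien-6-ol, via homoprenylmagnesium bromide 9 (not isolated)
Conditions: 8, Mg, THF, rt; then 7, −78 → 0 °C; aq. NH4Cl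
Reagents that add atoms: none
Why: Grignard addition to an aldehyde; the primary homoallylic bromide forms its organomagnesium reagent normally and the silyl ether is inert. The new carbinol centre is formed without control, which is immaterial because it is oxidised in the next step.

Step 6
Reactants: 10 (3R,6RS)-3-(tert-butyldimethylsilyloxy)-2,10-dimethylundeca-1,9-dien-6-ol
Product: 11 (R)-3-(tert-butyldimethylsilyloxy)-2,10-dimethylundeca-1,9-dien-6-one
Conditions: Dess–Martin periodinane, CH2Cl2, 0 °C → rt
Reagents that add atoms: none
Why: Dess–Martin oxidation of the secondary alcohol removes the uncontrolled centre; the C3 stereocentre is γ to the new carbonyl and can neither epimerise nor eliminate.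

Step 7
Reactants: 11 (R)-3-(tert-butyldimethylsilyloxy)-2,10-dimethylundeca-1,9-dien-6-one
Product: 13 (1E,6R)-6-(tert-butyldimethylsilyloxy)-1-methoxy-7-methyl-2-(3-methylbut-2-en-1-yl)octa-1,7-dien-3-one, via sodium enolate 12 (not isolated)
Conditions: NaH, HCO2Et, cat. EtOH, THF, 0 °C → rt; then Me2SO4, DMF, 0 °C → rt
Reagents that add atoms: ethyl formate, CCOC=O; dimethyl sulfate, COS(=O)(=O)OC
Why: Crossed Claisen condensation with ethyl formate gives the stabilised sodium enolate 12 of the β-keto aldehyde, which the hard electrophile dimethyl sulfate should alkylate on the less hindered formyl oxygen to the (E)-β-methoxy enone. Formylation at the other α-methylene gives a regioisomer that leads to the same ring B.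

Step 8
Reactants: 13 (1E,6R)-6-(tert-butyldimethylsilyloxy)-1-methoxy-7-methyl-2-(3-methylbut-2-en-1-yl)octa-1,7-dien-3-one
Product: 14 (1E,3Z,6R)-6-(tert-butyldimethylsilyloxy)-1-methoxy-7-methyl-2-(3-methylbut-2-en-1-yl)-3-(trimethylsilyloxy)octa-1,3,7-triene
Conditions: TMSOTf, Et3N, Et2O, 0 °C; pentane, filtration, used crude
Reagents that add atoms: trimethylsilyl trifluoromethanesulfonate, C[Si](C)(C)OS(=O)(=O)C(F)(F)F
Why: Soft enolisation of the enone at its only α'-methylene with silyl triflate and amine gives the silyl enol ether. The preferred (Z) enol ether places the C4 substituent outward, as the cycloaddition needs.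

Step 9
Reactants: 15 2,4,6-trihydroxyacetophenone; 16 diethyl oxalate
Product: 18 ethyl 5,7-dihydroxy-4-oxo-4H-chromene-2-carboxylate, via diketo ester 17 (not isolated)
Conditions: NaOEt, EtOH, reflux; then conc. HCl, EtOH, reflux
Reagents that add atoms: none
Why: Claisen condensation of the methyl ketone with the oxalate gives diketo ester 17. Acid then closes the pyranone by attack of an ortho hydroxyl on the α-keto carbon and loss of water (the classical chromone-2-carboxylate synthesis).

Step 10
Reactants: 18 ethyl 5,7-dihydroxy-4-oxo-4H-chromene-2-carboxylate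
Product: 19 ethyl 5-hydroxy-4-oxo-7-(triisopropylsilyloxy)-4H-chromene-2-carboxylate
Conditions: TIPSCl, imidazole, DMF, 0 °C → rt
Reagents that add atoms: triisopropylsilyl chloride, CC(C)[Si](Cl)(C(C)C)C(C)C
Why: Selective silylation of the C7 hydroxyl; the C5 hydroxyl is held in a strong hydrogen bond to the C4 carbonyl and is much less nucleophilic.

Step 11
Reactants: 19 ethyl 5-hydroxy-4-oxo-7-(triisopropylsilyloxy)-4H-chromene-2-carboxylate
Product: 20 5-hydroxy-2-(hydroxymethyl)-7-(triisopropylsilyloxy)-4H-chromen-4-one
Conditions: NaBH4, EtOH/THF, 0 °C; aq. NH4Cl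
Reagents that add atoms: none
Why: Borohydride reduction of a chromone-2-carboxylate ester to the primary alcohol, a known chemoselective reduction. The ester is activated by the oxygen-substituted acrylate system, whereas the pyranone carbonyl is a vinylogous ester and should stay untouched.

Step 12
Reactants: 20 5-hydroxy-2-(hydroxymethyl)-7-(triisopropylsilyloxy)-4H-chromen-4-one
Product: 21 5-hydroxy-4-oxo-7-(triisopropylsilyloxy)-4H-chromene-2-carbaldehyde
Conditions: MnO2, CH2Cl2, rt
Reagents that add atoms: none
Why: MnO2 oxidises the allylic-type primary alcohol on C2 to the aldehyde under neutral heterogeneous conditions that should leave the chelated phenol and the aryl silyl ether alone.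

Step 13
Reactants: 21 5-hydroxy-4-oxo-7-(triisopropylsilyloxy)-4H-chromene-2-carbaldehyde
Product: 22 2-ethynyl-5-hydroxy-7-(triisopropylsilyloxy)-4H-chromen-4-one
Conditions: dimethyl (1-diazo-2-oxopropyl)phosphonate, K2CO3, MeOH, 0 °C → rt
Reagents that add atoms: dimethyl (1-diazo-2-oxopropyl)phosphonate, CC(=O)C(=[N+]=[N-])P(=O)(OC)OC
Why: Seyferth–Gilbert homologation in the Ohira–Bestmann modification: the diazomethylphosphonate anion formed by methanolysis adds to the non-enolisable aldehyde, and the diazoalkene loses N2 with a 1,2-hydrogen shift to give the terminal alkyne. The reaction is run cold and short to spare the aryl silyl ether and the pyranone.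

Step 14
Reactants: 14 (1E,3Z,6R)-6-(tert-butyldimethylsilyloxy)-1-methoxy-7-methyl-2-(3-methylbut-2-en-1-yl)-3-(trimethylsilyloxy)octa-1,3,7-triene; 22 2-ethynyl-5-hydroxy-7-(triisopropylsilyloxy)-4H-chromen-4-one
Product: 25 2-{3-[(2R)-2-(tert-butyldimethylsilyloxy)-3-methylbut-3-en-1-yl]-4-hydroxy-5-(3-methylbut-2-en-1-yl)phenyl}-5-hydroxy-7-(triisopropylsilyloxy)-4H-chromen-4-one, via cycloadduct 23 (not isolated), via aryl trimethylsilyl ether 24 (not isolated)
Conditions: 14 (1.5 equiv), toluene, 4 Å MS, 100 °C, sealed tube; then PPTS (cat.), MeOH, 0 °C → rt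
Reagents that add atoms: none
Why: Thermal normal-electron-demand (4+2) cycloaddition, concerted but asynchronous: the diene terminus C4 (largest HOMO coefficient) bonds to the terminal alkyne carbon, the δ-position of the carbonyl-conjugated pyranone and site of the largest LUMO coefficient, while the methoxy-bearing C1 bonds to the chromonyl-substituted alkyne carbon. The closest known reaction type is the aromatic annulation of 1-methoxy-3-silyloxydienes with alkynyl ketones and esters to para-hydroxyaryl carbonyl compounds; 22 is a vinylogous alkynyl ketone, further activated by the C5–OH···O=C4 hydrogen bond. Ring B closes in this intermolecular cycloaddition (four carbons from 14, two from 22; new bonds C5'–C6' and C1'–C2') to give cyclohexa-1,4-diene 23. 23 then loses methanol by 1,4-elimination (allylic methoxy at C2', doubly allylic hydrogen at C5'), driven by aromatisation, to give aryl silyl ether 24, and mild methanolysis frees the C4' phenol. No stereocentre is created: the two sp3 ring carbons of 23 become aromatic, and the C2'' centre set in step 1 is remote from the reacting atoms and cannot epimerise under neutral thermal conditions. Regioselectivity (oxygen para to the chromonyl group) follows from the matched polarisation of both partners; chemoselectivity follows because the pyranone C2=C3 bond is a push–pull olefin in a quasi-aromatic ring and the prenyl and isopropenyl olefins are unactivated. The (1E,3Z) geometry of 14 puts both terminal substituents outward so that the s-cis conformer is accessible, and the molecular sieves take up the methanol that would otherwise desilylate unreacted diene.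

Step 15
Reactants: 25 2-{3-[(2R)-2-(tert-butyldimethylsilyloxy)-3-methylbut-3-en-1-yl]-4-hydroxy-5-(3-methylbut-2-en-1-yl)phenyl}-5-hydroxy-7-(triisopropylsilyloxy)-4H-chromen-4-one
Product: 26 5,7-dihydroxy-2-{4-hydroxy-3-[(2R)-2-hydroxy-3-methylbut-3-en-1-yl]-5-(3-methylbut-2-en-1-yl)phenyl}-4H-chromen-4-one
Conditions: TBAF, AcOH, THF, 0 °C → rt
Reagents that add atoms: none
Why: Fluoride cleaves both Si–O bonds (aryl triisopropylsilyl ether and secondary tert-butyldimethylsilyl ether). Acetic acid buffers the phenoxides so that the pyranone is not opened, and no stereocentre is affected.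

Compound list

1 | methacrolein (2-methylprop-2-enal) | C=C(C)C=O | starting material
2 | (R)-2-methylhexa-1,5-dien-3-yl diisopinocampheylborinate (formed in the flask) | C=CC[C@@H](OB([C@H]1C[C@H]2C[C@@H]([C@@H]1C)C2(C)C)[C@H]1C[C@H]2C[C@@H]([C@@H]1C)C2(C)C)C(C)=C | intermediate
3 | (R)-2-methylhexa-1,5-dien-3-ol | C=CC[C@@H](O)C(C)=C | intermediate
4 | (R)-tert-butyldimethyl[(2-methylhexa-1,5-dien-3-yl)oxy]silane | C=CC[C@@H](O[Si](C)(C)C(C)(C)C)C(C)=C | intermediate
5 | [(4R)-4-(tert-butyldimethylsilyloxy)-5-methylhex-5-en-1-yl]bis(3-methylbutan-2-yl)borane (formed in the flask) | CC(C)C(C)B(CCC[C@@H](O[Si](C)(C)C(C)(C)C)C(C)=C)C(C)C(C)C | intermediate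
6 | (R)-4-(tert-butyldimethylsilyloxy)-5-methylhex-5-en-1-ol | OCCC[C@@H](O[Si](C)(C)C(C)(C)C)C(C)=C | intermediate
7 | (R)-4-(tert-butyldimethylsilyloxy)-5-methylhex-5-enal | O=CCC[C@@H](O[Si](C)(C)C(C)(C)C)C(C)=C | intermediate
8 | 5-bromo-2-methylpent-2-ene | CC(C)=CCCBr | starting material
9 | (4-methylpent-3-en-1-yl)magnesium bromide (formed in the flask) | CC(C)=CCC[Mg]Br | intermediate
10 | (3R,6RS)-3-(tert-butyldimethylsilyloxy)-2,10-dimethylundeca-1,9-dien-6-ol | CC(C)=CCCC(O)CC[C@@H](O[Si](C)(C)C(C)(C)C)C(C)=C | intermediate
11 | (R)-3-(tert-butyldimethylsilyloxy)-2,10-dimethylundeca-1,9-dien-6-one | CC(C)=CCCC(=O)CC[C@@H](O[Si](C)(C)C(C)(C)C)C(C)=C | intermediate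
12 | sodium enolate of (6R)-6-(tert-butyldimethylsilyloxy)-7-methyl-2-(3-methylbut-2-en-1-yl)-3-oxooct-7-enal (formed in the flask) | [Na+].[O-]C=C(CC=C(C)C)C(=O)CC[C@@H](O[Si](C)(C)C(C)(C)C)C(C)=C | intermediate
13 | (1E,6R)-6-(tert-butyldimethylsilyloxy)-1-methoxy-7-methyl-2-(3-methylbut-2-en-1-yl)octa-1,7-dien-3-one | CO/C=C(CC=C(C)C)/C(=O)CC[C@@H](O[Si](C)(C)C(C)(C)C)C(C)=C | intermediate
14 | (1E,3Z,6R)-6-(tert-butyldimethylsilyloxy)-1-methoxy-7-methyl-2-(3-methylbut-2-en-1-yl)-3-(trimethylsilyloxy)octa-1,3,7-triene | CO/C=C(CC=C(C)C)/C(O[Si](C)(C)C)=C/C[C@@H](O[Si](C)(C)C(C)(C)C)C(C)=C | intermediate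
15 | 2,4,6-trihydroxyacetophenone | CC(=O)c1c(O)cc(O)cc1O | starting material
16 | diethyl oxalate | CCOC(=O)C(=O)OCC | starting material
17 | ethyl 2,4-dioxo-4-(2,4,6-trihydroxyphenyl)butanoate (formed in the flask) | CCOC(=O)C(=O)CC(=O)c1c(O)cc(O)cc1O | intermediate
18 | ethyl 5,7-dihydroxy-4-oxo-4H-chromene-2-carboxylate | CCOC(=O)c1cc(=O)c2c(O)cc(O)cc2o1 | intermediate
19 | ethyl 5-hydroxy-4-oxo-7-(triisopropylsilyloxy)-4H-chromene-2-carboxylate | CCOC(=O)c1cc(=O)c2c(O)cc(O[Si](C(C)C)(C(C)C)C(C)C)cc2o1 | intermediate
20 | 5-hydroxy-2-(hydroxymethyl)-7-(triisopropylsilyloxy)-4H-chromen-4-one | OCc1cc(=O)c2c(O)cc(O[Si](C(C)C)(C(C)C)C(C)C)cc2o1 | intermediate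
21 | 5-hydroxy-4-oxo-7-(triisopropylsilyloxy)-4H-chromene-2-carbaldehyde | O=Cc1cc(=O)c2c(O)cc(O[Si](C(C)C)(C(C)C)C(C)C)cc2o1 | intermediate
22 | 2-ethynyl-5-hydroxy-7-(triisopropylsilyloxy)-4H-chromen-4-one | C#Cc1cc(=O)c2c(O)cc(O[Si](C(C)C)(C(C)C)C(C)C)cc2o1 | intermediate
23 | 2-{5-[(2R)-2-(tert-butyldimethylsilyloxy)-3-methylbut-3-en-1-yl]-2-methoxy-3-(3-methylbut-2-en-1-yl)-4-(trimethylsilyloxy)cyclohexa-3,6-dien-1-yl}... written as the cyclohexa-1,4-diene cycloadduct, mixture of diastereomers at the two ring sp3 carbons (formed in the flask) | COC1C(CC=C(C)C)=C(O[Si](C)(C)C)C(C[C@@H](O[Si](C)(C)C(C)(C)C)C(C)=C)C=C1c1cc(=O)c2c(O)cc(O[Si](C(C)C)(C(C)C)C(C)C)cc2o1 | intermediate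
24 | 2-{3-[(2R)-2-(tert-butyldimethylsilyloxy)-3-methylbut-3-en-1-yl]-5-(3-methylbut-2-en-1-yl)-4-(trimethylsilyloxy)phenyl}-5-hydroxy-7-(triisopropylsilyloxy)-4H-chromen-4-one (formed in the flask) | C=C(C)[C@H](O[Si](C)(C)C(C)(C)C)Cc1cc(-c2cc(=O)c3c(O)cc(O[Si](C(C)C)(C(C)C)C(C)C)cc3o2)cc(CC=C(C)C)c1O[Si](C)(C)C | intermediate
25 | 2-{3-[(2R)-2-(tert-butyldimethylsilyloxy)-3-methylbut-3-en-1-yl]-4-hydroxy-5-(3-methylbut-2-en-1-yl)phenyl}-5-hydroxy-7-(triisopropylsilyloxy)-4H-chromen-4-one | C=C(C)[C@H](O[Si](C)(C)C(C)(C)C)Cc1cc(-c2cc(=O)c3c(O)cc(O[Si](C(C)C)(C(C)C)C(C)C)cc3o2)cc(CC=C(C)C)c1O | intermediate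
26 | 5,7-dihydroxy-2-{4-hydroxy-3-[(2R)-2-hydroxy-3-methylbut-3-en-1-yl]-5-(3-methylbut-2-en-1-yl)phenyl}-4H-chromen-4-one | C=C(C)[C@H](O)Cc1cc(-c2cc(=O)c3c(O)cc(O)cc3o2)cc(CC=C(C)C)c1O | target

Total step count: 15 (steps 1–8 to the diene, steps 9–13 to the alkyne, steps 14 and 15).
Longest linear sequence: 10 steps (steps 1–8, 14 and 15).

Steps least certain to work

Step 14 (key step). The alkyne is only a vinylogous acceptor, so cycloaddition may be slower than thermal decay of the diene or its protodesilylation by liberated methanol or by the chelated phenol; a stepwise conjugate addition that stops before ring closure is also conceivable. Fallback, setting out from 14 and rejoining the route at 26: the same diene would be combined with methyl propiolate, an alkynyl ester of the proven class, and the flavone would be built afterwards.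
- Cycloaddition and methanolysis as in step 14 should give methyl 3-[(2R)-2-(tert-butyldimethylsilyloxy)-3-methylbut-3-en-1-yl]-4-hydroxy-5-(3-methylbut-2-en-1-yl)benzoate F1.
- Silylation (TBSOTf, 2,6-lutidine) would give methyl 4-(tert-butyldimethylsilyloxy)-3-[(2R)-2-(tert-butyldimethylsilyloxy)-3-methylbut-3-en-1-yl]-5-(3-methylbut-2-en-1-yl)benzoate F2.
- In parallel, 15 would be silylated at the para hydroxyl (TIPSCl, imidazole) to 1-[2,6-dihydroxy-4-(triisopropylsilyloxy)phenyl]ethan-1-one F3.
- Crossed Claisen condensation of the polyanion of F3 (LiN(SiMe3)2, THF) with F2 would give 1-{4-(tert-butyldimethylsilyloxy)-3-[(2R)-2-(tert-butyldimethylsilyloxy)-3-methylbut-3-en-1-yl]-5-(3-methylbut-2-en-1-yl)phenyl}-3-[2,6-dihydroxy-4-(triisopropylsilyloxy)phenyl]propane-1,3-dione F4.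
- Mild acid-catalysed cyclodehydration (cat. TsOH, toluene, 60 °C) would close the pyranone to 2-{4-(tert-butyldimethylsilyloxy)-3-[(2R)-2-(tert-butyldimethylsilyloxy)-3-methylbut-3-en-1-yl]-5-(3-methylbut-2-en-1-yl)phenyl}-5-hydroxy-7-(triisopropylsilyloxy)-4H-chromen-4-one F5.
- The conditions of step 15 would then give 26.

Step 13. Under K2CO3/MeOH the aryl silyl ether may be lost by methanolysis, and methoxide may add to C2 of the electron-poor pyranone or to the newly formed electron-poor alkyne. Fallback, setting out from 18 and rejoining at 22: the homologation would be done before silylation, so that the C7 phenoxide formed under the basic conditions deactivates the pyranone and no silyl ether is exposed.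
- Borohydride reduction of 18 would give 5,7-dihydroxy-2-(hydroxymethyl)-4H-chromen-4-one F6.
- MnO2 would give 5,7-dihydroxy-4-oxo-4H-chromene-2-carbaldehyde F7.
- The Ohira–Bestmann reagent with excess K2CO3 would give 2-ethynyl-5,7-dihydroxy-4H-chromen-4-one F8.
- Selective silylation of the C7 hydroxyl (TIPSCl, imidazole) would give 22.

Step 7. Competing C-methylation of the enolate, aldol self-condensation of the ketone under NaH, or hydrolysis of the methoxymethylene ketone during work-up may erode the material. Fallback, setting out from 11 and rejoining at 26: the ketone would be converted into a 1-amino-3-silyloxydiene, a known and more reactive diene class.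
- Heating 11 with tert-butoxybis(dimethylamino)methane would give the enaminone (1E,6R)-6-(tert-butyldimethylsilyloxy)-1-(dimethylamino)-7-methyl-2-(3-methylbut-2-en-1-yl)octa-1,7-dien-3-one F9.
- KN(SiMe3)2 and TBSCl would give (1E,3Z,6R)-3,6-bis(tert-butyldimethylsilyloxy)-1-(dimethylamino)-7-methyl-2-(3-methylbut-2-en-1-yl)octa-1,3,7-triene F10.
- Cycloaddition of F10 with 22 and loss of dimethylamine on mild acid work-up should give the tris-silyl flavone F5 already described, which the conditions of step 15 convert into 26.

Step 3. Hydroboration of the isopropenyl group may compete, since the two terminal olefins differ only in substitution. Fallback, setting out from 4 and rejoining at 7: an aldehyde-selective, nitrite-modified Wacker oxidation (PdCl2(PhCN)2, CuCl2, AgNO2, t-BuOH/MeNO2, O2) would oxidise the monosubstituted vinyl group of 4 directly to aldehyde 7. The 1,1-disubstituted olefin is inert to Wacker chemistry, and the fallback makes no new compound.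

Step 11. Hydride may attack the pyranone (conjugate reduction at C2 or reduction of C4=O) in competition with the ester, or the aryl silyl ether may be cleaved in the basic alcoholic medium. Fallback, setting out from 15 and rejoining at 21: the ester and alcohol stages would be bypassed.
- Claisen condensation of 15 with ethyl acetate (NaH, THF) and acid cyclodehydration would give 5,7-dihydroxy-2-methyl-4H-chromen-4-one F11.
- Selective silylation (TIPSCl, imidazole) would give 5-hydroxy-2-methyl-7-(triisopropylsilyloxy)-4H-chromen-4-one F12.
- Riley oxidation of the activated 2-methyl group (SeO2, dioxane, reflux) would give aldehyde 21.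

Further compounds

F1 | step 14 | methyl 3-[(2R)-2-(tert-butyldimethylsilyloxy)-3-methylbut-3-en-1-yl]-4-hydroxy-5-(3-methylbut-2-en-1-yl)benzoate | C=C(C)[C@H](O[Si](C)(C)C(C)(C)C)Cc1cc(C(=O)OC)cc(CC=C(C)C)c1O
F2 | step 14 | methyl 4-(tert-butyldimethylsilyloxy)-3-[(2R)-2-(tert-butyldimethylsilyloxy)-3-methylbut-3-en-1-yl]-5-(3-methylbut-2-en-1-yl)benzoate | C=C(C)[C@H](O[Si](C)(C)C(C)(C)C)Cc1cc(C(=O)OC)cc(CC=C(C)C)c1O[Si](C)(C)C(C)(C)C
F3 | step 14 | 1-[2,6-dihydroxy-4-(triisopropylsilyloxy)phenyl]ethan-1-one | CC(=O)c1c(O)cc(O[Si](C(C)C)(C(C)C)C(C)C)cc1O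
F4 | step 14 | 1-{4-(tert-butyldimethylsilyloxy)-3-[(2R)-2-(tert-butyldimethylsilyloxy)-3-methylbut-3-en-1-yl]-5-(3-methylbut-2-en-1-yl)phenyl}-3-[2,6-dihydroxy-4-(triisopropylsilyloxy)phenyl]propane-1,3-dione | C=C(C)[C@H](O[Si](C)(C)C(C)(C)C)Cc1cc(C(=O)CC(=O)c2c(O)cc(O[Si](C(C)C)(C(C)C)C(C)C)cc2O)cc(CC=C(C)C)c1O[Si](C)(C)C(C)(C)C
F5 | step 14 | 2-{4-(tert-butyldimethylsilyloxy)-3-[(2R)-2-(tert-butyldimethylsilyloxy)-3-methylbut-3-en-1-yl]-5-(3-methylbut-2-en-1-yl)phenyl}-5-hydroxy-7-(triisopropylsilyloxy)-4H-chromen-4-one | C=C(C)[C@H](O[Si](C)(C)C(C)(C)C)Cc1cc(-c2cc(=O)c3c(O)cc(O[Si](C(C)C)(C(C)C)C(C)C)cc3o2)cc(CC=C(C)C)c1O[Si](C)(C)C(C)(C)C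
F6 | step 13 | 5,7-dihydroxy-2-(hydroxymethyl)-4H-chromen-4-one | OCc1cc(=O)c2c(O)cc(O)cc2o1
F7 | step 13 | 5,7-dihydroxy-4-oxo-4H-chromene-2-carbaldehyde | O=Cc1cc(=O)c2c(O)cc(O)cc2o1
F8 | step 13 | 2-ethynyl-5,7-dihydroxy-4H-chromen-4-one | C#Cc1cc(=O)c2c(O)cc(O)cc2o1
F9 | step 7 | (1E,6R)-6-(tert-butyldimethylsilyloxy)-1-(dimethylamino)-7-methyl-2-(3-methylbut-2-en-1-yl)octa-1,7-dien-3-one | CN(C)/C=C(CC=C(C)C)/C(=O)CC[C@@H](O[Si](C)(C)C(C)(C)C)C(C)=C
F10 | step 7 | (1E,3Z,6R)-3,6-bis(tert-butyldimethylsilyloxy)-1-(dimethylamino)-7-methyl-2-(3-methylbut-2-en-1-yl)octa-1,3,7-triene | CN(C)/C=C(CC=C(C)C)/C(O[Si](C)(C)C(C)(C)C)=C/C[C@@H](O[Si](C)(C)C(C)(C)C)C(C)=C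
F0 | step 3 | none | none
F11 | step 11 | 5,7-dihydroxy-2-methyl-4H-chromen-4-one | Cc1cc(=O)c2c(O)cc(O)cc2o1
F12 | step 11 | 5-hydroxy-2-methyl-7-(triisopropylsilyloxy)-4H-chromen-4-one | Cc1cc(=O)c2c(O)cc(O[Si](C(C)C)(C(C)C)C(C)C)cc2o1
A1 | alternative 1 | diisopropyl[(5-methylhex-4-en-1-yn-1-yl)oxy]{[(3R)-2-methylhex-1-en-5-yn-3-yl]oxy}silane | CC(C)=CCC#CO[Si](C(C)C)(C(C)C)O[C@H](CC#C)C(C)=C
A2 | alternative 1 | flavone with the C4' oxygen and the carbinol oxygen bridged by diisopropylsilylene (seven-membered dioxasilepine), 5-hydroxy-7-(triisopropylsilyloxy) | C=C(C)[C@H]1Cc2cc(-c3cc(=O)c4c(O)cc(O[Si](C(C)C)(C(C)C)C(C)C)cc4o3)cc(CC=C(C)C)c2O[Si](C(C)C)(C(C)C)O1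
A3 | alternative 2 | 2-[3,5-bis(3-methylbut-2-en-1-yl)-4-(triisopropylsilyloxy)phenyl]-5-hydroxy-7-(triisopropylsilyloxy)-4H-chromen-4-one | CC(C)=CCc1cc(-c2cc(=O)c3c(O)cc(O[Si](C(C)C)(C(C)C)C(C)C)cc3o2)cc(CC=C(C)C)c1O[Si](C(C)C)(C(C)C)C(C)C
A4 | alternative 2 | (R)-mono-epoxide of A3: 2-{3-{[(2R)-3,3-dimethyloxiran-2-yl]methyl}-5-(3-methylbut-2-en-1-yl)-4-(triisopropylsilyloxy)phenyl}-5-hydroxy-7-(triisopropylsilyloxy)-4H-chromen-4-one | CC1(C)O[C@@H]1Cc1cc(-c2cc(=O)c3c(O)cc(O[Si](C(C)C)(C(C)C)C(C)C)cc3o2)cc(CC=C(C)C)c1O[Si](C(C)C)(C(C)C)C(C)C
A5 | alternative 2 | 5-hydroxy-2-{3-[(2R)-2-hydroxy-3-methylbut-3-en-1-yl]-5-(3-methylbut-2-en-1-yl)-4-(triisopropylsilyloxy)phenyl}-7-(triisopropylsilyloxy)-4H-chromen-4-one | C=C(C)[C@H](O)Cc1cc(-c2cc(=O)c3c(O)cc(O[Si](C(C)C)(C(C)C)C(C)C)cc3o2)cc(CC=C(C)C)c1O[Si](C(C)C)(C(C)C)C(C)C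
A6 | alternative 3 | 2-(2-diazoacetyl)-6-{4-(tert-butyldimethylsilyloxy)-3-[(2R)-2-(tert-butyldimethylsilyloxy)-3-methylbut-3-en-1-yl]-5-(3-methylbut-2-en-1-yl)phenyl}-4H-pyran-4-one | C=C(C)[C@H](O[Si](C)(C)C(C)(C)C)Cc1cc(-c2cc(=O)cc(C(=O)C=[N+]=[N-])o2)cc(CC=C(C)C)c1O[Si](C)(C)C(C)(C)C
A7 | alternative 3 | (ethynyloxy)triisopropylsilane | C#CO[Si](C(C)C)(C(C)C)C(C)C
A8 | alternative 3 | 2-{4-(tert-butyldimethylsilyloxy)-3-[(2R)-2-(tert-butyldimethylsilyloxy)-3-methylbut-3-en-1-yl]-5-(3-methylbut-2-en-1-yl)phenyl}-5-hydroxy-7-(triisopropylsilyloxy)-4H-chromen-4-one | C=C(C)[C@H](O[Si](C)(C)C(C)(C)C)Cc1cc(-c2cc(=O)c3c(O)cc(O[Si](C(C)C)(C(C)C)C(C)C)cc3o2)cc(CC=C(C)C)c1O[Si](C)(C)C(C)(C)C
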